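## Structural features

The target is a rearranged abietane whose hub is a cyclobutane (ring D: C1, C10, C9, C11). Ring B (C5–C10) shares the C9–C10 bond with it, ring A (C1–C5, C10) the C1–C10 bond and ring C (C8, C9, C11–C14) the C9–C11 bond; C13 is also the spiro atom of a methylcyclopropane (C13, C15, C16). Atoms keep this numbering throughout, and β means the face of ring B that carries the C10 methyl. There are eleven contiguous stereocentres (C1, C5–C13, C15). Every small substituent of ring B (5-H, 6-OAc, 7-OH, 8-H, 9-OH, 10-Me) is β, so rings A, C and D all hang from the α face; A/B, B/C, B/D and C/D are cis-fused and ring A is trans-fused to the cyclobutane. Fragile elements are the β-hydroxy ketone array (7-OH and 9-OH relative to the C14 ketone), the two tertiary cyclobutanols, the cis-6,7-diol monoacetate (acyl migration), the acyl cyclopropane, and the trans A/D junction, which can epimerise at C1 whenever C11 is a ketone. The real difficulty is the fully substituted cyclobutane with two vicinal tertiary carbinols next to a quaternary carbon, together with five oxygen functions of which only two are acetylated. The key step exploits the C1–C10 bond of ring D: a quaternary, methyl-bearing C10 bonded to a C1–H that carries the one-carbon branch C2 is what remains when the angular carbon of an α-diazo cyclopentanone shifts from the acyl carbon to the diazo carbon.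

## Logic of the disconnections

42 to 40. The O6–acetyl bond is cut, then the C6–O and C7–O bonds together, leading through 41 to the C6=C7 olefin 40. All rings hang from the α face, so delivery of both oxygens from outside must give the 6β,7β pattern, and the sensitive β-hydroxy ketone then exists only in the last two compounds. Two stereocentres disappear. The forward steps need β-face attack and a monoacetylation that tells O6 from O7.

40 to 37. The C3 and C14 carbonyls go back to carbinols (39), the three silyl groups are restored (38) and the O12–acetyl bond is cut (37). Ketones at C3 and C14 would not survive the enolate, hydride and ketyl steps before them, and a C14 ketone beside a C12 aldehyde would doubly activate the cyclopropane. The gain is a pattern in which one fluoride step and one oxidation unveil both ketones. The demand is that O12 be acetylated while it is the only free secondary hydroxyl.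

37 to 36. The C11–C12 bond is cut (retron: cis-vicinal diol). Ring C opens and C11 and C12 cease to be stereocentres. The forward coupling must bring C12 onto the cyclobutanone face syn to C8, hold both oxygens on one metal, and outrun opening of the cyclopropylcarbinyl ketyl.

36 to 34. Both carbonyls are reduced (35) and O11 is joined to C12 as a seven-membered lactone (34). The lactone keeps the C11 hydroxyl and the C12 carboxyl masked until one hydride step frees both. The demand is clean reduction of a hindered lactone.

34 to 32. The C6=C7 bond is traced through enol triflate 33 to a C7 ketone. That ketone is what bond formation at C5 and C8 needs; removing it costs two steps. Enolisation must go toward C6, not the C8 methine.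

32 to 31. The C4–C5 bond is cut, opening ring A to an enone and an isopropenyl carbinol ether. This removes a quaternary carbon next to a tertiary one and the C5 stereocentre. The forward step must form a congested bond and deliver C4 to the α face of C5; a tertiary radical tethered through C1 does both.

31 to 27 and 8. The C8–C14 bond is cut (aldol retron), the enone is saturated (29 to 28) and the O11–C12 ester bond is cut. O11 is cis to C8 on the cyclobutane, so an ester there can deliver C14 only to C8 and only from the α face; this fixes regio- and stereochemistry at C8 and installs the C13/C15 unit. The demands are α′-enolisation without ester attack and closure of a seven-membered ring.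

27 to 21. The ketal and silyl groups are restored (26), the C2–C3 bond is cut to a C2 organometallic and methacrolein, and C2 is returned through iodide 23 and alcohol 22 to ester 21. This removes the C3–C4 unit of ring A. The forward steps need a primary organolithium that survives beside the cyclobutane.

21 to 18 (key). The C1–C10 bond is cut and C10 reattached to C2, expanding ring D to an α-diazo cyclopentanone. The strained ring is exchanged for a hydrindanone in which the C9/C10 cis pair is easy to set. The forward rearrangement must beat hydride shift and O–H insertion, and C1 must be equilibrated afterwards.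

18 to 9. Diazo group, ketal, silyl groups, the C9–O bond (through epoxide 13) and the C11–O bond (through dienol ether 10) are removed in turn. Every oxygen is placed by enone chemistry of 9. The demands are γ-oxidation anti to the methyl and nucleophilic epoxidation syn to it.

8 to 1 and 4. The acid returns to ester 7 and diester 6; the C13–C16 and C13–C15 bonds are cut to 4 and cyclic sulfate 3, made from 1. The stereocentre of 1 becomes C15 by inversion, and the two carbonyls are told apart by their relation to the methyl group.

## Other disconnections considered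

Alternative 1: The cut goes through C4–C5 and C9–C10, unravelling rings A and B into the (Z)-aryl epoxy diene A1. In the forward direction MeAlCl2 would open the C3–C4 epoxide, C5 would bond to C4, and the C10 cation would be captured by the arene at C9 to give the cis-fused tricycle A2. In its favour: two rings, two C–C bonds and three stereocentres in one step, with the C3 oxygen, the gem-dimethyl group and all ring C carbons (the cyclopropane carbons as an allyl group) in place. On ring economy for A and B, and on having the C3 oxygen from the start, it is the better plan. Against it: C9 is an arene carbon that must become a tertiary carbinol, the arene must be dearomatised to carry C11–OH, C12–OAc, the spiro centre and the C14 ketone, and the C1–C11 bond would have to be made late between an unactivated methylene and that ring, for which no dependable reaction can be named. A stepwise cation from a Z olefin can also leak to the trans series. The chosen plan is longer for rings A and C but settles the cyclobutane and the C9/C10 pair first, by a reaction of fixed stereochemical course.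

Alternative 2: The cut goes through C5–C10 and C8–C9, dividing the target into the enantiopure cyclobutenone A3 and the (E,E)-diene A4. Under Me2AlCl or high pressure a Diels–Alder reaction would close ring B and give the cis-fused bicyclo[4.2.0]octenone A5. In its favour: it is convergent, sets C5, C8, C9 and C10 in one suprafacial event, leaves a C6=C7 olefin for the cis-diol, and delivers ring D with the C11 ketone. In bonds, stereocentres and step count at the key step it is better than the ring contraction, and in predictability of relative configuration it is at least its equal. Against it: the dienophile is a tetrasubstituted, α-alkoxy olefin that must form two adjacent fully substituted carbons, one next to the neopentyl diene terminus. A 4-substituted cyclobutenone can also open to a vinylketene, which would consume it and erase its stereocentre at the temperature a slow cycloaddition needs. The chosen plan draws C9 and C10 from 9 by reliable enone chemistry; the alternative puts the whole risk into one sterically extreme bimolecular step.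

Alternative 3: The cut is at C13–C15 and at the C12–O bond, leaving the tetracyclic homoallylic mesylate A6 with a C12=C13 olefin and a tert-butyl carbonate on O11. Ionisation of the C15 mesylate in buffered trifluoroethanol would let the olefin participate: C13 bonds to C15 with inversion and the carbonate carbonyl oxygen traps C12, giving cyclic carbonate A7. In its favour: C12, C13 and C15 are set in one step, the cis-11,12 relationship is enforced by the carbonate ring, and the cyclopropane never meets radical or reductive chemistry. On that last point it is better than the chosen plan, whose ring C closure places a ketyl beside the cyclopropane. Against it: it presupposes the whole tetracycle, so it does not shorten the approach to the cyclobutane; the cation can leak to cyclobutyl, homoallyl and elimination products; and the face on which C15 bonds is controlled only by remote centres, whereas the chosen plan takes the C13/C15 relationship from 1 in two steps. For ring C the two are comparable in step count; the tactic could replace steps 24–27 but not the key step.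

Key step: step 13

Remarks on the chemistry:
- α and β refer to the faces of ring B as defined above; on the cyclobutane, positions are stated relative to O9 or the C10 methyl.
- Assumption: the peracid of step 6 attacks anti to the angular methyl, so O11 is trans to the methyl and, after step 8, trans to O9 and cis to C8.
- The configurations of 18 and 21 at C9, C10, C11 and C1 were checked against 42 and 9 and agree; no structural correction is needed. Only spectator groups are changed: triethylsilyl on O11, and trifluoroacetyl instead of formyl activation for diazo transfer.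
- C10 is the only carbon on the acyl carbon of 18, so which group migrates is not in question; the competition is with hydride shift from C11–H and O–H insertion.
- C3 (steps 16–28) and C14 (steps 20–28) are not controlled and are carried as epimer mixtures; both become carbonyl carbons in step 29.

## Route

Step 1
Reactants: 1 (R)-propane-1,2-diol
Product: 3 (4R)-4-methyl-1,3,2-dioxathiolane 2,2-dioxide, via cyclic sulfite 2 (not isolated)
Conditions: SOCl2, CH2Cl2, 0 → 40 °C; then RuCl3·xH2O (cat.), NaIO4, MeCN/H2O, 0 °C
Reagents that add atoms: thionyl chloride O=S(Cl)Cl; sodium periodate [Na+].[O-]I(=O)(=O)=O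
Why: Cyclic sulfite formation followed by ruthenium-catalysed oxidation at sulfur gives the cyclic sulfate; the stereocentre is not touched.

Step 2
Reactants: 4 dimethyl malonate; 3 (4R)-4-methyl-1,3,2-dioxathiolane 2,2-dioxide
Product: 6 dimethyl (2S)-2-methylcyclopropane-1,1-dicarboxylate, via sodium alkyl sulfate 5 (not isolated)
Conditions: NaH (2.2 equiv), DME, 0 → 60 °C
Reagents that add atoms: none
Why: Malonate double alkylation: the anion opens the cyclic sulfate at the primary carbon and the second anion closes the three-membered ring (3-exo-tet) at the secondary carbon with inversion, turning the R centre of 3 into the S centre that becomes C15.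

Step 3
Reactants: 6 dimethyl (2S)-2-methylcyclopropane-1,1-dicarboxylate
Product: 7 methyl (1R,2S)-1-formyl-2-methylcyclopropane-1-carboxylate
Conditions: i-Bu2AlH (1.05 equiv), CH2Cl2, −78 °C; aq. potassium sodium tartrate
Reagents that add atoms: none
Why: Partial reduction of a geminal diester: hydride goes to the less hindered ester, trans to the ring methyl, and the aluminium hemiacetal, chelated by the neighbouring ester, persists at −78 °C and releases the aldehyde on work-up. This site selection defines the quaternary centre (future C13) with formyl (future C14) trans and ester (future C12) cis to the methyl.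

Step 4
Reactants: 7 methyl (1R,2S)-1-formyl-2-methylcyclopropane-1-carboxylate
Product: 8 (1R,2S)-1-formyl-2-methylcyclopropane-1-carboxylic acid
Conditions: LiOH·H2O, THF/H2O, 0 °C; 1 M HCl to pH 3
Reagents that add atoms: lithium hydroxide [Li+].[OH-]
Why: Saponification of the remaining ester; the α-carbon is quaternary and cannot epimerise, and retro-Claisen loss of the formyl group is disfavoured because it would need a cyclopropyl ester enolate.

Step 5
Reactants: 9 (S)-Hajos–Parrish ketone
Product: 10 heteroannular dienol ethyl ether (7-ethoxy-7,9(11)-dien-2-one)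
Conditions: HC(OEt)3, p-TsOH·H2O (cat.), EtOH, 23 °C
Reagents that add atoms: triethyl orthoformate CCOC(OCC)OCC
Why: Acid-catalysed dienol ether formation is selective for the enone, as in the steroid 3-alkoxy-3,5-diene series; the neopentyl cyclopentanone does not react and the only γ-hydrogen (C11) fixes the diene as C7=C8–C9=C11.

Step 6
Reactants: 10 heteroannular dienol ethyl ether
Product: 11 11α-hydroxy-8-ene-2,7-dione
Conditions: mCPBA, NaHCO3, THF/H2O (5:1), 0 °C
Reagents that add atoms: 3-chloroperbenzoic acid O=C(OO)c1cccc(Cl)c1; water O
Why: The peracid epoxidises the electron-rich diene at the distal C9=C11 bond anti to the angular methyl, the enol ether opens the epoxide, and water hydrolyses the oxocarbenium ion to the γ-hydroxy enone (the classical 6-hydroxylation of steroid dienol ethers). This sets C11 with its oxygen trans to the methyl.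

Step 7
Reactants: 11 11α-hydroxy-8-ene-2,7-dione
Product: 12 11α-triethylsilyloxy-8-ene-2,7-dione
Conditions: Et3SiCl, imidazole, DMF, 0 °C
Reagents that add atoms: chlorotriethylsilane CC[Si](Cl)(CC)CC
Why: Silylation prevents base-induced isomerisation of the γ-hydroxy enone to the 1,4-diketone in the next step and places a bulky group on the α face.

Step 8
Reactants: 12 11α-triethylsilyloxy-8-ene-2,7-dione
Product: 13 8β,9β-epoxy-11α-triethylsilyloxy-2,7-dione
Conditions: 30% aq. H2O2, NaOH (0.2 equiv), MeOH, −10 °C
Reagents that add atoms: hydrogen peroxide OO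
Why: Weitz–Scheffer nucleophilic epoxidation: hydroperoxide adds to C9 cis to the angular methyl, the usual course for angularly methylated bicyclic enones, reinforced by the α silyloxy group at C11; this sets the C9–O bond β. Low temperature and substoichiometric base limit β-elimination of the C11 silyloxy group.

Step 9
Reactants: 13 8β,9β-epoxy-11α-triethylsilyloxy-2,7-dione
Product: 14 9β-hydroxy-11α-triethylsilyloxy-cis-hydrindane-2,7-dione
Conditions: SmI2 (2.2 equiv), THF/MeOH, −90 °C
Reagents that add atoms: none
Why: SmI2 reduces the C7 ketone to a ketyl, the α C–O bond of the epoxide breaks to the enolate, and protonation gives the β-hydroxy ketone; C9 is untouched and the isolated C2 ketone is not reduced at this temperature.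

Step 10
Reactants: 14 9β-hydroxy-11α-triethylsilyloxy-cis-hydrindane-2,7-dione
Product: 15 9β,11α-bis(triethylsilyloxy)-cis-hydrindane-2,7-dione
Conditions: Et3SiOTf, 2,6-lutidine, CH2Cl2, −78 → 0 °C
Reagents that add atoms: triethylsilyl trifluoromethanesulfonate CC[Si](CC)(CC)OS(=O)(=O)C(F)(F)F
Why: The hindered tertiary alcohol needs the silyl triflate; 2,6-lutidine at low temperature does not enolise the ketones.

Step 11
Reactants: 15 9β,11α-bis(triethylsilyloxy)-cis-hydrindane-2,7-dione
Product: 16 7,7-ethylenedioxy-9β,11α-bis(triethylsilyloxy)-cis-hydrindan-2-one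
Conditions: (Me3SiOCH2)2, Me3SiOTf (cat.), CH2Cl2, −78 → −20 °C; pyridine
Reagents that add atoms: 1,2-bis(trimethylsilyloxy)ethane C[Si](C)(C)OCCO[Si](C)(C)C
Why: Aprotic silyl-triflate-catalysed ketalisation avoids dehydration of the β-silyloxy ketone and takes the unhindered C7 cyclohexanone in preference to the neopentyl C2 cyclopentanone.

Step 12
Reactants: 16 7,7-ethylenedioxy-9β,11α-bis(triethylsilyloxy)-cis-hydrindan-2-one
Product: 18 1-diazo-7,7-ethylenedioxy-9β,11α-bis(triethylsilyloxy)-cis-hydrindan-2-one, via trifluoroacetyl ketone 17 (not isolated)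
Conditions: LiN(SiMe3)2, THF, −78 °C; CF3CO2CH2CF3; then MeSO2N3, Et3N, H2O, MeCN, 23 °C
Reagents that add atoms: methanesulfonyl azide CS(=O)(=O)N=[N+]=[N-]
Why: Detrifluoroacetylative diazo transfer: the C2 ketone can enolise only toward C1, the enolate is trifluoroacetylated at −78 °C before β-elimination of O11 can occur, and the activated methine takes up N2 from the sulfonyl azide with loss of the trifluoroacetyl group.

Step 13
Reactants: 18 1-diazo-7,7-ethylenedioxy-9β,11α-bis(triethylsilyloxy)-cis-hydrindan-2-one
Product: 21 methyl ester of the ring B/ring D cis-bicyclo[4.2.0]octane (CO2Me on C1 cis to the C10 methyl), via ketene 19 (not isolated), via kinetic ester epimers 20 (not isolated)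
Conditions: hν (365 nm), MeOH, −20 °C; then NaOMe (0.3 equiv), MeOH, 23 °C
Reagents that add atoms: methanol CO
Why: Direct irradiation of the ring-locked s-cis α-diazo ketone expels N2 while C10, the only carbon on the acyl carbon, shifts to C1 (Wolff rearrangement) to give ketene 19, which methanol captures as ester 20. The closest known reaction type is the photochemical ring contraction of angular-methyl 2-diazo hydrindan-1-ones used for D-nor steroids. Ring D arises by a 1,2-shift and not by a cyclisation, so no ring-closure mode applies and the cis C9–C10 junction is inherited unchanged. C10 migrates with retention, so the only new stereocentre is C1: it is first set by kinetic protonation of the ketene-derived enol and then corrected by methoxide equilibration, which puts the ester on the convex face, cis to the C10 methyl and trans to the C11 silyloxy group. The selectivity needed is rearrangement over 1,2-hydride shift from C11–H and over O–H insertion of a free carbene; the enforced s-cis geometry (concerted loss of N2 from the singlet excited state), low temperature and the weakly donating silyloxy group at C11 secure it. The C7 ketone is masked as a dioxolane so that it neither absorbs light nor competes in step 12.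

Step 14
Reactants: 21 methyl ester of the ring B/ring D bicycle
Product: 22 C2 primary alcohol
Conditions: LiAlH4, THF, 0 °C
Reagents that add atoms: none
Why: Standard hydride reduction of the ester; silyl ethers and dioxolane are inert and C1 keeps its configuration.

Step 15
Reactants: 22 C2 primary alcohol
Product: 23 C2 primary iodide
Conditions: I2, PPh3, imidazole, CH2Cl2, 0 → 23 °C
Reagents that add atoms: iodine II
Why: Appel-type iodination by SN2 displacement of the oxyphosphonium group at the primary carbon.

Step 16
Reactants: 23 C2 primary iodide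
Product: 26 C3 triisopropylsilyl ether with the side chain C1–CH2–CH(OSi-i-Pr3)–C(CH3)=CH2, via organolithium 24 (not isolated), via lithium alkoxide 25 (not isolated)
Conditions: t-BuLi (2.1 equiv), Et2O/pentane, −78 °C; methacrolein; then i-Pr3SiOTf, −78 → 0 °C
Reagents that add atoms: methacrolein CC(=C)C=O; triisopropylsilyl trifluoromethanesulfonate CC(C)[Si](C(C)C)(C(C)C)OS(=O)(=O)C(F)(F)F
Why: Iodine–lithium exchange at −78 °C gives the primary organolithium, which adds 1,2 to methacrolein, and the alkoxide is silylated in the same flask. C3 is not controlled and is later oxidised; the isopropenyl group supplies C4 and both of its methyl carbons.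

Step 17
Reactants: 26 C3 triisopropylsilyl ether
Product: 27 7-oxo-9β,11-diol
Conditions: 1 M aq. HCl, THF, 23 °C
Reagents that add atoms: water O
Why: Aqueous acid hydrolyses the dioxolane and both triethylsilyl ethers, while the much more acid-stable triisopropylsilyl ether should remain; this frees O11 for acylation and C7 for enone chemistry.

Step 18
Reactants: 27 7-oxo-9β,11-diol; 8 (1R,2S)-1-formyl-2-methylcyclopropane-1-carboxylic acid
Product: 28 11-O-[(1R,2S)-1-formyl-2-methylcyclopropanecarbonyl] ester
Conditions: 2,4,6-Cl3C6H2COCl, Et3N, THF; then DMAP, toluene, 23 → 40 °C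
Reagents that add atoms: none
Why: Yamaguchi esterification through the mixed anhydride acylates the secondary O11 hydroxyl and not the tertiary O9 hydroxyl. Because O11 is cis to C8 on the cyclobutane, the ester holds the aldehyde carbon (C14) under the α face of ring B.

Step 19
Reactants: 28 11-O-acyl keto aldehyde
Product: 29 5-en-7-one
Conditions: IBX, DMSO/PhF, 70 °C
Reagents that add atoms: none
Why: IBX dehydrogenation of the ketone through its enol; only the C5–C6 bond can be desaturated because C9 carries no hydrogen, so the regiochemistry is self-correcting.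

Step 20
Reactants: 29 5-en-7-one
Product: 31 aldol lactone with the C8–C14 bond (9,14-bis-O-triethylsilyl; 8β-H), via silyl dienol ether 30 (not isolated)
Conditions: Et3SiOTf (3.5 equiv), i-Pr2NEt, CH2Cl2, −78 → −30 °C
Reagents that add atoms: triethylsilyl trifluoromethanesulfonate CC[Si](CC)(CC)OS(=O)(=O)C(F)(F)F
Why: Soft enolisation at the only α′ position (C8) gives the cross-conjugated silyl dienol ether, and the silyl triflate then promotes an intramolecular Mukaiyama aldol onto the tethered aldehyde with silyl transfer to O14; a silyl enol ether does not attack the ester, so Claisen-type acyl transfer is excluded. The seven-membered lactone can form only with C14 on the α face, which sets C8 (H8 β); C14 is uncontrolled and O9 is silylated in the same flask.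

Step 21
Reactants: 31 aldol lactone
Product: 32 tricyclic 7-ketone with ring A closed (C4–C5 bond; 5β-H)
Conditions: Fe(acac)3, PhSiH3, EtOH/(CH2OH)2, 60 °C
Reagents that add atoms: none
Why: Iron hydride hydrogen-atom transfer to the CH2 terminus of the isopropenyl group gives the tertiary C4 radical, which adds 6-exo-trig to C5 of the enone (radical conjugate addition of Giese type, suited to congested quaternary–tertiary bonds); the α-keto radical is then reduced and protonated. The tether from C1 can reach C5 only from the α face, so C5 is set with its hydrogen β (cis A/B) and C4 becomes the gem-dimethyl carbon.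

Step 22
Reactants: 32 tricyclic 7-ketone
Product: 33 6-en-7-yl triflate
Conditions: KN(SiMe3)2, PhNTf2, THF, −78 °C
Reagents that add atoms: N-phenylbis(trifluoromethanesulfonimide) O=S(=O)(N(c1ccccc1)S(=O)(=O)C(F)(F)F)C(F)(F)F
Why: Kinetic deprotonation removes a C6 methylene hydrogen in preference to the hindered C8 methine, and the enolate is triflated on oxygen.

Step 23
Reactants: 33 6-en-7-yl triflate
Product: 34 6-ene
Conditions: Pd(OAc)2 (cat.), PPh3, HCO2H, n-Bu3N, DMF, 60 °C
Reagents that add atoms: none
Why: Palladium-catalysed formate reduction of the enol triflate (oxidative addition to zerovalent palladium, formate exchange, decarboxylation, reductive elimination) leaves the C6=C7 olefin without touching C8.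

Step 24
Reactants: 34 6-ene
Product: 35 11,12-diol (C11 secondary cyclobutanol, C12 primary alcohol)
Conditions: LiAlH4, THF, 0 → 23 °C
Reagents that add atoms: none
Why: Hydride reduction opens the lactone to both alcohols in one step; silyl ethers and the olefin are inert.

Step 25
Reactants: 35 11,12-diol
Product: 36 11-oxo-12-al
Conditions: Dess–Martin periodinane, NaHCO3, CH2Cl2, 0 → 23 °C
Reagents that add atoms: none
Why: Dess–Martin oxidation under buffered, non-basic conditions converts both alcohols without epimerising C1, which is now α to a cyclobutanone.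

Step 26
Reactants: 36 11-oxo-12-al
Product: 37 ring C closed, 11,12-cis-diol
Conditions: SmI2 (2.5 equiv), THF, −78 °C; aq. NaHCO3
Reagents that add atoms: none
Why: SmI2-mediated intramolecular pinacol coupling (ketyl addition, 6-exo, closing ring C): the C8–C14 link lets C12 reach the cyclobutanone only on the face syn to C8, so the C11 hydroxyl ends cis to O9, and binding of both oxygens to one trivalent samarium centre gives the cis-11,12-diol, which sets C12. α-Alkoxy carbonyl partners are tolerated in such couplings, and the strained, pre-organised ketone should trap the ketyl before the cyclopropane opens.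

Step 27
Reactants: 37 11,12-cis-diol
Product: 38 12-acetate
Conditions: Ac2O, pyridine, DMAP (cat.), CH2Cl2, 0 → 23 °C
Reagents that add atoms: acetic anhydride CC(=O)OC(C)=O
Why: Acetylation of the only free secondary hydroxyl; the tertiary C11 hydroxyl does not react under these conditions.

Step 28
Reactants: 38 12-acetate
Product: 39 3,9,11,14-tetraol 12-acetate
Conditions: HF·pyridine, pyridine/THF, 0 → 40 °C
Reagents that add atoms: none
Why: Buffered HF·pyridine cleaves the three silyl ethers without acyl migration (no basic fluoride) and without ionising the cyclopropylcarbinol.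

Step 29
Reactants: 39 3,9,11,14-tetraol 12-acetate
Product: 40 3,14-dione
Conditions: Dess–Martin periodinane, NaHCO3, CH2Cl2, 0 °C
Reagents that add atoms: none
Why: Dess–Martin oxidation of the two secondary alcohols gives both ketones and erases the uncontrolled C3 and C14 centres; buffering keeps the β,γ-unsaturated C14 ketone from moving into conjugation.

Step 30
Reactants: 40 3,14-dione
Product: 41 6β,7β-diol
Conditions: OsO4 (cat.), NMO, acetone/H2O, 23 °C
Reagents that add atoms: N-methylmorpholine N-oxide C[N+]1([O-])CCOCC1; water O
Why: Upjohn dihydroxylation: OsO4 adds suprafacially from the convex β face, anti to both allylic substituents (C4 on C5, C14 on C8), setting C6 and C7 together.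

Step 31
Reactants: 41 6β,7β-diol
Product: 42 CNP0157858.2
Conditions: Ac2O (1.1 equiv), 2,4,6-collidine, CH2Cl2, −20 → 0 °C
Reagents that add atoms: acetic anhydride CC(=O)OC(C)=O
Why: Kinetic monoacetylation: O6 is expected to be the equatorial, more exposed hydroxyl, while O7 is pseudo-axial, flanked by the branched C8 and hydrogen-bonded toward O9 and the C14 carbonyl. The tertiary hydroxyls are inert and the mild base avoids dehydration of the β-hydroxy ketone.

## Compound list

1 | (R)-propane-1,2-diol | C[C@@H](O)CO | starting material
2 | (4R)-4-methyl-1,3,2-dioxathiolane 2-oxide (cyclic sulfite, both sulfur epimers) | C[C@@H]1COS(=O)O1 | intermediate (not isolated)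
3 | (4R)-4-methyl-1,3,2-dioxathiolane 2,2-dioxide (cyclic sulfate) | C[C@@H]1COS(=O)(=O)O1 | intermediate
4 | dimethyl malonate | COC(=O)CC(=O)OC | starting material
5 | sodium (2R)-4,4-bis(methoxycarbonyl)butan-2-yl sulfate | COC(=O)C(C[C@@H](C)OS(=O)(=O)[O-])C(=O)OC.[Na+] | intermediate (not isolated)
6 | dimethyl (2S)-2-methylcyclopropane-1,1-dicarboxylate | C[C@H]1CC1(C(=O)OC)C(=O)OC | intermediate
7 | methyl (1R,2S)-1-formyl-2-methylcyclopropane-1-carboxylate (formyl trans to methyl) | C[C@H]1C[C@@]1(C=O)C(=O)OC | intermediate
8 | (1R,2S)-1-formyl-2-methylcyclopropane-1-carboxylic acid (carboxyl cis to methyl) | C[C@H]1C[C@@]1(C=O)C(=O)O | intermediate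
9 | (S)-Hajos–Parrish ketone, (7aS)-7a-methyl-2,3,7,7a-tetrahydro-1H-indene-1,5(6H)-dione | O=C1CC[C@]2(C)C(=O)CCC2=C1 | starting material
10 | dienol ethyl ether of 9: 7-ethoxy-7,9(11)-dien-2-one, 10β-methyl | C1CC(OCC)=CC3=CCC(=O)[C@@]13C | intermediate
11 | 11α-hydroxy-8-ene-2,7-dione (hydroxyl trans to the C10 methyl) | C1CC(=O)C=C3[C@@H](O)CC(=O)[C@@]13C | intermediate
12 | 11α-triethylsilyloxy-8-ene-2,7-dione | C1CC(=O)C=C3[C@@H](O[Si](CC)(CC)CC)CC(=O)[C@@]13C | intermediate
13 | 8β,9β-epoxy-11α-triethylsilyloxy-2,7-dione (epoxide cis to the C10 methyl) | C1CC(=O)[C@@H]2O[C@@]23[C@@H](O[Si](CC)(CC)CC)CC(=O)[C@@]13C | intermediate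
14 | 9β-hydroxy-11α-triethylsilyloxy-cis-hydrindane-2,7-dione | C1CC(=O)C[C@@]3(O)[C@@H](O[Si](CC)(CC)CC)CC(=O)[C@@]13C | intermediate
15 | 9β,11α-bis(triethylsilyloxy)-cis-hydrindane-2,7-dione | C1CC(=O)C[C@@]3(O[Si](CC)(CC)CC)[C@@H](O[Si](CC)(CC)CC)CC(=O)[C@@]13C | intermediate
16 | 7,7-ethylenedioxy-9β,11α-bis(triethylsilyloxy)-cis-hydrindan-2-one | C1CC2(OCCO2)C[C@@]3(O[Si](CC)(CC)CC)[C@@H](O[Si](CC)(CC)CC)CC(=O)[C@@]13C | intermediate
17 | 1-trifluoroacetyl derivative of 16 (C1 epimers and enol) | C1CC2(OCCO2)C[C@@]3(O[Si](CC)(CC)CC)[C@@H](O[Si](CC)(CC)CC)C(C(=O)C(F)(F)F)C(=O)[C@@]13C | intermediate (not isolated)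
18 | 1-diazo-7,7-ethylenedioxy-9β,11α-bis(triethylsilyloxy)-cis-hydrindan-2-one | C1CC2(OCCO2)C[C@@]3(O[Si](CC)(CC)CC)[C@@H](O[Si](CC)(CC)CC)C(=[N+]=[N-])C(=O)[C@@]13C | intermediate
19 | ring-contracted ketene (C1=C2=O on the ring B/ring D bicyclo[4.2.0]octane) | C1CC2(OCCO2)C[C@@]3(O[Si](CC)(CC)CC)[C@@H](O[Si](CC)(CC)CC)C(=C=O)[C@@]13C | intermediate (not isolated)
20 | ring B/ring D methyl ester as C1 epimers | C1CC2(OCCO2)C[C@@]3(O[Si](CC)(CC)CC)[C@@H](O[Si](CC)(CC)CC)C(C(=O)OC)[C@@]13C | intermediate (not isolated)
21 | ring B/ring D methyl ester: cis-bicyclo[4.2.0]octane, 7-dioxolane, 9,11-bis-O-triethylsilyl (O11 trans to O9), CO2Me on C1 cis to the C10 methyl | C1CC2(OCCO2)C[C@@]3(O[Si](CC)(CC)CC)[C@@H](O[Si](CC)(CC)CC)[C@H](C(=O)OC)[C@@]13C | intermediate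
22 | C2 primary alcohol (CH2OH on C1) | C1CC2(OCCO2)C[C@@]3(O[Si](CC)(CC)CC)[C@@H](O[Si](CC)(CC)CC)[C@H](CO)[C@@]13C | intermediate
23 | C2 primary iodide (CH2I on C1) | C1CC2(OCCO2)C[C@@]3(O[Si](CC)(CC)CC)[C@@H](O[Si](CC)(CC)CC)[C@H](CI)[C@@]13C | intermediate
24 | C2 organolithium | C1CC2(OCCO2)C[C@@]3(O[Si](CC)(CC)CC)[C@@H](O[Si](CC)(CC)CC)[C@H](C[Li])[C@@]13C | intermediate (not isolated)
25 | lithium alkoxide of the C3 allylic alcohol (both C3 epimers) | C1CC2(OCCO2)C[C@@]3(O[Si](CC)(CC)CC)[C@@H](O[Si](CC)(CC)CC)[C@H](CC(O[Li])C(C)=C)[C@@]13C | intermediate (not isolated)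
26 | C3 triisopropylsilyl ether, side chain CH2–CH(OSi-i-Pr3)–C(CH3)=CH2 on C1 (both C3 epimers) | C1CC2(OCCO2)C[C@@]3(O[Si](CC)(CC)CC)[C@@H](O[Si](CC)(CC)CC)[C@H](CC(O[Si](C(C)C)(C(C)C)C(C)C)C(C)=C)[C@@]13C | intermediate
27 | 7-oxo-9β,11-diol (O11 trans to O9) | C1CC(=O)C[C@@]3(O)[C@@H](O)[C@H](CC(O[Si](C(C)C)(C(C)C)C(C)C)C(C)=C)[C@@]13C | intermediate
28 | 11-O-[(1R,2S)-1-formyl-2-methylcyclopropanecarbonyl] ester of 27 | C1CC(=O)C[C@@]3(O)[C@@H](OC(=O)[C@]4(C=O)C[C@@H]4C)[C@H](CC(O[Si](C(C)C)(C(C)C)C(C)C)C(C)=C)[C@@]13C | intermediate
29 | 5-en-7-one of 28 | C1=CC(=O)C[C@@]3(O)[C@@H](OC(=O)[C@]4(C=O)C[C@@H]4C)[C@H](CC(O[Si](C(C)C)(C(C)C)C(C)C)C(C)=C)[C@@]13C | intermediate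
30 | 7-triethylsilyloxy-5,7-diene, 9-O-triethylsilyl | C1=CC(O[Si](CC)(CC)CC)=C[C@@]3(O[Si](CC)(CC)CC)[C@@H](OC(=O)[C@]4(C=O)C[C@@H]4C)[C@H](CC(O[Si](C(C)C)(C(C)C)C(C)C)C(C)=C)[C@@]13C | intermediate (not isolated)
31 | aldol lactone: C8–C14 bond, seven-membered lactone O11–C12(=O)–C13–C14–C8–C9–C11, 9,14-bis-O-triethylsilyl, 8β-H (C14 epimers) | C1=CC(=O)[C@@H]5[C@@]3(O[Si](CC)(CC)CC)[C@@H](OC(=O)[C@]4(C5O[Si](CC)(CC)CC)C[C@@H]4C)[C@H](CC(O[Si](C(C)C)(C(C)C)C(C)C)C(C)=C)[C@@]13C | intermediate
32 | ring A closed: C4–C5 bond, 5β-H, gem-dimethyl C4, 7-ketone | [C@H]16CC(=O)[C@@H]5[C@@]3(O[Si](CC)(CC)CC)[C@@H](OC(=O)[C@]4(C5O[Si](CC)(CC)CC)C[C@@H]4C)[C@H](CC(O[Si](C(C)C)(C(C)C)C(C)C)C6(C)C)[C@@]13C | intermediate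
33 | 6-en-7-yl triflate | [C@H]16C=C(OS(=O)(=O)C(F)(F)F)[C@@H]5[C@@]3(O[Si](CC)(CC)CC)[C@@H](OC(=O)[C@]4(C5O[Si](CC)(CC)CC)C[C@@H]4C)[C@H](CC(O[Si](C(C)C)(C(C)C)C(C)C)C6(C)C)[C@@]13C | intermediate
34 | 6-ene | [C@H]16C=C[C@@H]5[C@@]3(O[Si](CC)(CC)CC)[C@@H](OC(=O)[C@]4(C5O[Si](CC)(CC)CC)C[C@@H]4C)[C@H](CC(O[Si](C(C)C)(C(C)C)C(C)C)C6(C)C)[C@@]13C | intermediate
35 | 11,12-diol (lactone opened) | [C@H]16C=C[C@@H](C(O[Si](CC)(CC)CC)[C@@]4(CO)C[C@@H]4C)[C@@]3(O[Si](CC)(CC)CC)[C@@H](O)[C@H](CC(O[Si](C(C)C)(C(C)C)C(C)C)C6(C)C)[C@@]13C | intermediate
36 | 11-oxo-12-al | [C@H]16C=C[C@@H](C(O[Si](CC)(CC)CC)[C@@]4(C=O)C[C@@H]4C)[C@@]3(O[Si](CC)(CC)CC)C(=O)[C@H](CC(O[Si](C(C)C)(C(C)C)C(C)C)C6(C)C)[C@@]13C | intermediate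
37 | ring C closed, 11,12-cis-diol (both hydroxyls cis to O9) | C1=C[C@H]2C(O[Si](CC)(CC)CC)[C@]3(C[C@@H]3C)[C@H](O)[C@@]3(O)[C@@H]4CC(O[Si](C(C)C)(C(C)C)C(C)C)C(C)(C)[C@@H]1[C@@]4(C)[C@@]23O[Si](CC)(CC)CC | intermediate
38 | 12-acetate of 37 | C1=C[C@H]2C(O[Si](CC)(CC)CC)[C@]3(C[C@@H]3C)[C@H](OC(C)=O)[C@@]3(O)[C@@H]4CC(O[Si](C(C)C)(C(C)C)C(C)C)C(C)(C)[C@@H]1[C@@]4(C)[C@@]23O[Si](CC)(CC)CC | intermediate
39 | 3,9,11,14-tetraol 12-acetate (C3 and C14 epimers) | C1=C[C@H]2C(O)[C@]3(C[C@@H]3C)[C@H](OC(C)=O)[C@@]3(O)[C@@H]4CC(O)C(C)(C)[C@@H]1[C@@]4(C)[C@@]23O | intermediate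
40 | 3,14-dione, 6-ene, 12-acetate, 9,11-diol | C1=C[C@H]2C(=O)[C@]3(C[C@@H]3C)[C@H](OC(C)=O)[C@@]3(O)[C@@H]4CC(=O)C(C)(C)[C@@H]1[C@@]4(C)[C@@]23O | intermediate
41 | 6β,7β-diol (6-deacetyl target) | O[C@@H]1[C@H](O)[C@H]2C(=O)[C@]3(C[C@@H]3C)[C@H](OC(C)=O)[C@@]3(O)[C@@H]4CC(=O)C(C)(C)[C@@H]1[C@@]4(C)[C@@]23O | intermediate
42 | CNP0157858.2 | CC(=O)O[C@@H]1[C@H](O)[C@H]2C(=O)[C@]3(C[C@@H]3C)[C@H](OC(C)=O)[C@@]3(O)[C@@H]4CC(=O)C(C)(C)[C@@H]1[C@@]4(C)[C@@]23O | target

## Step count and least certain steps

Total: 31 steps. Longest linear sequence: 27 steps (steps 5–31, from 9 to 42). The four-step branch from 1 and 4 to 8 (steps 1–4) joins in step 18.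

Step 13 (key step). Most likely failure: 1,2-hydride shift from C11–H to the carbene carbon, or O–H insertion into methanol, may outrun a contraction that builds ring strain; β-elimination of the C11 silyloxy group during methoxide equilibration is a further loss. Fallback: the same C10 shift run as an ionic process. Setting out from 16, the lithium enolate (LiN(SiMe3)2, −78 °C) is brominated with N-bromosuccinimide to the α-bromo ketone F1. With NaOMe in MeOH (AgSbF6 if ionisation is slow) methoxide adds to the C2 carbonyl and C10 shifts to C1 as bromide leaves (semibenzilic, quasi-Favorskii rearrangement; no α′-hydrogen allows the cyclopropanone pathway). The same methoxide equilibration at C1 returns the route at 21.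

Step 20. Most likely failure: slow closure of the seven-membered lactone ring, so that intermolecular aldol addition or Prins-type attack of the isopropenyl group on the activated aldehyde takes over. Fallback: a reductively generated metal enolate instead of an enol silane. Setting out from 29, the silyl dienol ether (Et3SiOTf, Et3N) is brominated with N-bromosuccinimide to the 8-bromo enone F2 (O9 silylated). CrCl2/LiI in THF then forms the chromium enolate at C8 only (chromium Reformatsky reaction); it adds to the tethered aldehyde through a closed chelated transition state and does not attack esters, giving the hydroxy lactone F3. Et3SiOTf/2,6-lutidine converts this into 31.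

Step 21. Most likely failure: premature reduction of the tertiary radical (net hydrogenation of the isopropenyl group), because closure to a ring trans-fused to the cyclobutane is slowed by strain while hydride and silane are present. Fallback: the same radical generated without a hydrogen-atom donor. Setting out from 31, Mukaiyama hydration of the isopropenyl group (Co(acac)2, PhSiH3, O2, i-PrOH) gives the tertiary alcohol F4; oxalyl chloride followed by aqueous CsHCO3 gives the caesium oxalate F5. Visible-light photoredox oxidation ([Ir(dF(CF3)ppy)2(dtbbpy)]PF6, blue light, DME/DMF/H2O) releases CO2 and the C4 radical, which can add to C5 without competition; the route is rejoined at 32.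

Step 26. Most likely failure: opening of the cyclopropane from the cyclopropylcarbinyl ketyl at C12, reductive loss of the C9 silyloxy group from the cyclobutanone ketyl, or poor cis/trans control at C12.

Step 31. Most likely failure: poor site selectivity between O6 and O7, and acyl migration between them. Fallback: stereoelectronic instead of steric control. Setting out from 41, MeC(OMe)3 and pyridinium p-toluenesulfonate give the cyclic 6,7-orthoacetate F6. Its hydrolytic opening (80% aq. AcOH, 0 °C) places the acetate on the axial oxygen, the one that direct acylation disfavours, so whichever hydroxyl is axial, one of the two methods leads to 42.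

## Further compounds

F1 | step 13 | 1-bromo-7,7-ethylenedioxy-9β,11α-bis(triethylsilyloxy)-cis-hydrindan-2-one (C1 epimers) | C1CC2(OCCO2)C[C@@]3(O[Si](CC)(CC)CC)[C@@H](O[Si](CC)(CC)CC)C(Br)C(=O)[C@@]13C
F2 | step 20 | 8-bromo-5-en-7-one, 9-O-triethylsilyl, 11-O-acyl (C8 epimers) | C1=CC(=O)C(Br)[C@@]3(O[Si](CC)(CC)CC)[C@@H](OC(=O)[C@]4(C=O)C[C@@H]4C)[C@H](CC(O[Si](C(C)C)(C(C)C)C(C)C)C(C)=C)[C@@]13C
F3 | step 20 | 14-hydroxy aldol lactone, 9-O-triethylsilyl (C14 epimers) | C1=CC(=O)[C@@H]5[C@@]3(O[Si](CC)(CC)CC)[C@@H](OC(=O)[C@]4(C5O)C[C@@H]4C)[C@H](CC(O[Si](C(C)C)(C(C)C)C(C)C)C(C)=C)[C@@]13C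
F4 | step 21 | C4 tertiary alcohol from hydration of 31 | C1=CC(=O)[C@@H]5[C@@]3(O[Si](CC)(CC)CC)[C@@H](OC(=O)[C@]4(C5O[Si](CC)(CC)CC)C[C@@H]4C)[C@H](CC(O[Si](C(C)C)(C(C)C)C(C)C)C(C)(C)O)[C@@]13C
F5 | step 21 | caesium oxalate of F4 | C1=CC(=O)[C@@H]5[C@@]3(O[Si](CC)(CC)CC)[C@@H](OC(=O)[C@]4(C5O[Si](CC)(CC)CC)C[C@@H]4C)[C@H](CC(O[Si](C(C)C)(C(C)C)C(C)C)C(C)(C)OC(=O)C(=O)[O-])[C@@]13C.[Cs+]
F6 | step 31 | cyclic 6,7-(1-methoxyethylidene) orthoacetate of 41 | COC1(C)O[C@@H]2[C@H](O1)[C@H]3C(=O)[C@]4(C[C@@H]4C)[C@H](OC(C)=O)[C@@]5(O)[C@@H]6CC(=O)C(C)(C)[C@@H]2[C@@]6(C)[C@@]35O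
A1 | alternative 1 | (Z)-aryl epoxy diene: 3-allyl-1,2,4-trimethoxy-5-[(3Z)-4-methyl-6-(3,3-dimethyloxiran-2-yl)hex-3-en-1-yl]benzene | c1(CC/C=C(C)\CC[C@@H]2OC2(C)C)c(OC)c(CC=C)c(OC)c(OC)c1
A2 | alternative 1 | cis-fused 3-hydroxy-11,12,14-trimethoxy-13-allyl tricycle | C1Cc2c(OC)c(CC=C)c(OC)c(OC)c2[C@@]3(C)CC[C@H](O)C(C)(C)[C@@H]13
A3 | alternative 2 | 2-benzyloxy-4-(tert-butyldimethylsilyloxymethyl)-3-methylcyclobut-2-en-1-one | O=C1C(OCc2ccccc2)=C(C)[C@H]1CO[Si](C)(C)C(C)(C)C
A4 | alternative 2 | (2E,4E)-7,7-dimethoxy-6,6-dimethylhepta-2,4-dienyl 4-methoxybenzyl ether | COc1ccc(COC/C=C/C=C/C(C)(C)C(OC)OC)cc1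
A5 | alternative 2 | cis-fused bicyclo[4.2.0]octenone (rings B and D) | C1=C[C@@H](COCc2ccc(OC)cc2)[C@@]3(OCc4ccccc4)C(=O)[C@H](CO[Si](C)(C)C(C)(C)C)[C@@]3(C)[C@H]1C(C)(C)C(OC)OC
A6 | alternative 3 | tetracyclic C12=C13 olefin with C15 mesylate and 11-O-tert-butyl carbonate | CC1(C)O[C@@H]2[C@H](O1)[C@H]3[C@@H](O[Si](C)(C)C(C)(C)C)C(C[C@H](OS(C)(=O)=O)C)=C[C@@]7(OC(=O)OC(C)(C)C)[C@@H]5CC(=O)C(C)(C)[C@@H]2[C@@]5(C)[C@@]37O
A7 | alternative 3 | spirocyclopropane 11,12-cyclic carbonate | CC1(C)O[C@@H]2[C@H](O1)[C@H]3[C@@H](O[Si](C)(C)C(C)(C)C)[C@]4(C[C@@H]4C)[C@@H]8OC(=O)O[C@@]87[C@@H]5CC(=O)C(C)(C)[C@@H]2[C@@]5(C)[C@@]37O
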